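## Retrosynthetic overview

1. The target comes from a one-pot hydrogenolysis and desilylation of an octabenzyl bis(triethylsilyl) dimer alcohol.
2. The all-cis C2/C3/C4 triad of the upper unit comes from asymmetric hydrogenation with dynamic kinetic resolution of a 4-aryl-flavan-3-one.
3. Key disconnection, C4(upper)–C6(lower): the silyl enol ether of a flavan-3-one is turned into an enolonium (trivalent-iodine umpolung) and attacked by ring A of the complete lower flavan. Both carbons are nucleophilic in their native forms.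
4. Both halves come from one racemic tetra-O-benzyl flavan-3-one. The lower unit is made by dynamic kinetic resolution (C2, C3), DDQ/H2O at C4 (4β-OH) and silylation; the upper unit is used as its trimethylsilyl enol ether.
5. The flavan-3-one comes from a flav-3-ene by hydroboration and oxidation. Ring C is closed by chalcone reduction–cyclisation; rings A and B are bought (gallacetophenone, 3,4-bis(benzyloxy)benzaldehyde). No ring is formed afterwards.

Assumption: the sense of induction of RuCl2[(S)-XylBINAP][(S)-DAIPEN] in step 6 is taken by analogy with α-substituted cycloalkanones; if the cis-alcohol of step 6 proves to be the antipode, the (R)/(R) catalyst is used in that step.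

Conventions: flavan numbering is used (O1, C2, C3, C4, C4a, C5–C8, C8a). The "upper unit" is the flavan-3-ol whose C4 carries the aryl bond; the "lower unit" is the flavan-3,4-diol joined through its C6. The CIP letters at C3 of the lower unit and C4 of the upper unit change with the protecting groups (priority changes only); the SMILES show the same spatial arrangement as the target throughout.

## Route

Step 1
Reactants: 1 2',3',4'-trihydroxyacetophenone (gallacetophenone)
Product: 2 1-[3,4-bis(benzyloxy)-2-hydroxyphenyl]ethan-1-one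
Conditions: BnBr (2.1 equiv), K2CO3, DMF, rt
Reagents that add atoms: benzyl bromide, BrCc1ccccc1
Why: Williamson ether synthesis in which the 3- and 4-hydroxyls are alkylated while the 2-hydroxyl, hydrogen-bonded to the acetyl carbonyl and far less nucleophilic, stays free for the later ring closure.

Step 2
Reactants: 2 1-[3,4-bis(benzyloxy)-2-hydroxyphenyl]ethan-1-one; 3 3,4-bis(benzyloxy)benzaldehyde
Product: 4 (E)-1-[3,4-bis(benzyloxy)-2-hydroxyphenyl]-3-[3,4-bis(benzyloxy)phenyl]prop-2-en-1-one (2'-hydroxychalcone)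
Conditions: KOH, EtOH/THF, rt
Reagents that add atoms: none
Why: Claisen–Schmidt (crossed aldol) condensation in which the acetophenone enolate adds to the non-enolisable aldehyde and dehydration gives the (E)-chalcone.

Step 3
Reactants: 4 (E)-2'-hydroxychalcone
Product: 6 rac-7,8-bis(benzyloxy)-2-[3,4-bis(benzyloxy)phenyl]-2H-chromene (flav-3-ene), via allylic alcohol 5 (not isolated)
Conditions: NaBH4, iPrOH/THF, 50 °C; then aq AcOH, 50 °C
Reagents that add atoms: none
Why: 1,2-reduction of the chalcone carbonyl followed by acid-induced dehydrative cyclisation of the 2-hydroxyphenyl allylic alcohol (Clark-Lewis flav-3-ene synthesis), in which the phenol oxygen closes ring C at the far allylic terminus and the new C2 stereocentre is deliberately racemic.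

Step 4
Reactants: 6 rac-flav-3-ene
Product: 8 rac-(2R*,3S*)-7,8-bis(benzyloxy)-2-[3,4-bis(benzyloxy)phenyl]chroman-3-ol (2,3-trans), via alkylborane 7 (not isolated)
Conditions: BH3·THF, THF, 0 °C to rt; then NaOH, H2O2, 0 °C
Reagents that add atoms: borane (as BH3·THF), B (boron held only in 7); hydrogen peroxide, OO (the hydroxyl oxygen)
Why: Brown hydroboration–oxidation in which boron adds syn to C3 (away from the electron-rich benzylic C4) on the face opposite the 2-aryl group, so that stereoretentive oxidation gives the racemic 2,3-trans alcohol.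

Step 5
Reactants: 8 rac-2,3-trans-flavan-3-ol
Product: 9 rac-7,8-bis(benzyloxy)-2-[3,4-bis(benzyloxy)phenyl]chroman-3-one (flavan-3-one)
Conditions: Dess–Martin periodinane, NaHCO3, CH2Cl2, rt
Reagents that add atoms: none
Why: Dess–Martin oxidation under buffered neutral conditions gives the sensitive flavan-3-one without over-oxidation or cleavage of the benzyl ethers.

Step 6
Reactants: 9 rac-flavan-3-one
Product: 10 (2R,3R)-7,8-bis(benzyloxy)-2-[3,4-bis(benzyloxy)phenyl]chroman-3-ol (2,3-cis)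
Conditions: H2 (20 atm), RuCl2[(S)-XylBINAP][(S)-DAIPEN] (1 mol%), KOtBu (0.2 equiv), iPrOH/toluene, 25 °C
Reagents that add atoms: none
Why: Noyori asymmetric hydrogenation with dynamic kinetic resolution, by analogy with α-aryl and α-alkoxy cycloalkanones, in which KOtBu racemises C2 (benzylic, α-aryloxy, α to the ketone) faster than reduction and the chiral divalent ruthenium hydride reduces one enantiomer from the face anti to the 2-aryl group, which sets C3 and fixes C2 as the 2,3-cis (2R,3R) alcohol.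

Step 7
Reactants: 10 (2R,3R)-cis-flavan-3-ol
Product: 11 (2R,3R,4S)-7,8-bis(benzyloxy)-2-[3,4-bis(benzyloxy)phenyl]chromane-3,4-diol (2,3-cis-3,4-trans)
Conditions: DDQ (1.5 equiv), CH2Cl2/H2O (10:1), rt
Reagents that add atoms: water, O
Why: benzylic C–H oxidation by DDQ (hydride abstraction at C4, para to the 7-benzyloxy group) followed by capture of the cation by water trans to the axial 3-hydroxyl, which sets C4 as 4β as is general for 2,3-cis flavan-3-ols.

Step 8
Reactants: 11 (2R,3R,4S)-flavan-3,4-diol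
Product: 12 (2R,3S,4S)-7,8-bis(benzyloxy)-2-[3,4-bis(benzyloxy)phenyl]-3,4-bis(triethylsilyloxy)chromane
Conditions: Et3SiCl, imidazole, DMAP, DMF, rt
Reagents that add atoms: chlorotriethylsilane, CC[Si](Cl)(CC)CC
Why: silyl ether formation that removes both competing O-nucleophiles and makes the benzylic C4–O bond a poor leaving group for the Lewis-acidic coupling, with no change at any stereocentre.

Step 9
Reactants: 9 rac-flavan-3-one
Product: 13 rac-{[7,8-bis(benzyloxy)-2-[3,4-bis(benzyloxy)phenyl]-2H-chromen-3-yl]oxy}trimethylsilane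
Conditions: Me3SiOTf, Et3N, CH2Cl2, 0 °C
Reagents that add atoms: trimethylsilyl trifluoromethanesulfonate, C[Si](C)(C)OS(=O)(=O)C(F)(F)F
Why: soft enolisation (silyl enol ether formation) in which the more accessible benzylic C4 proton is lost to give the enol ether conjugated with ring A, the C2 configuration being irrelevant because 9 is racemic.

Step 10
Reactants: 13 rac-trimethylsilyl enol ether; 12 bis(triethylsilyl) lower unit
Product: 15 7,8-bis(benzyloxy)-2-[3,4-bis(benzyloxy)phenyl]-4-{(2R,3S,4S)-7,8-bis(benzyloxy)-2-[3,4-bis(benzyloxy)phenyl]-3,4-bis(triethylsilyloxy)chroman-6-yl}chroman-3-one (C2 and C4 of the ketone unit unassigned), via enolonium iodane 14 (not isolated)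
Conditions: PhI(OH)OTs (1.05 equiv), BF3·OEt2 (1.1 equiv), CH2Cl2, −78 °C, 10 min; then 12 (2.5 equiv), −78 to −50 °C; Et3N
Reagents that add atoms: [hydroxy(tosyloxy)iodo]benzene, Cc1ccc(cc1)S(=O)(=O)OI(O)c1ccccc1 (its atoms are held only in 14)
Why: Proposed new method: PhI(OH)OTs activated by BF3·OEt2 converts the silyl enol ether into an O-bound trivalent-iodine enolate in which the normally nucleophilic C4 has become an electrophile (an α-keto cation stabilised by ring A and its para 7-benzyloxy group, at the oxidation level of a 3-hydroxyflavylium ion), and the most nucleophilic arene carbon of 12 (C6, para to the pyran oxygen and ortho to the 7-benzyloxy group) attacks C4 in a Friedel–Crafts sense with loss of PhI, the closest known reaction type being the Koser-reagent enolonium α-arylation of ketone silyl enol ethers by electron-rich arenes; no stereocentre has to be controlled here because C2 and C4 of the new ketone are both set in step 11.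

Step 11
Reactants: 15 dimer ketone (mixture of upper-unit C2/C4 stereoisomers)
Product: 16 (2R,3R,4S)-7,8-bis(benzyloxy)-2-[3,4-bis(benzyloxy)phenyl]-4-{(2R,3S,4S)-7,8-bis(benzyloxy)-2-[3,4-bis(benzyloxy)phenyl]-3,4-bis(triethylsilyloxy)chroman-6-yl}chroman-3-ol (all-cis upper unit)
Conditions: H2 (50 atm), RuCl2[XylBINAP][DAIPEN] (5 mol%; matched ligand pair, of the handedness that delivers the (2R,3R,4S) upper unit), KOtBu (0.5 equiv), iPrOH/toluene, 30 °C
Reagents that add atoms: none
Why: Proposed new method: under KOtBu both α-stereocentres of the ketone (C2 and C4, each benzylic) epimerise faster than the carbonyl is hydrogenated, the 2,4-cis ketone reacts fastest because hydride can enter from the face opposite both aryl groups, and the catalyst enantiomer that selects the (2R) series of this ketone is used, so the four stereoisomers of 15 converge on the all-cis alcohol with C2, C3 and C4 set together, the closest known reaction type being Noyori asymmetric hydrogenation with dynamic kinetic resolution of α,α'-disubstituted cyclic ketones to all-cis alcohols.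

Step 12
Reactants: 16 protected dimer alcohol
Product: 18 (2R,3R,4R)-2-(3,4-dihydroxyphenyl)-4-[(2R,3R,4S)-2-(3,4-dihydroxyphenyl)-3,4,7,8-tetrahydroxychroman-6-yl]chromane-3,7,8-triol (CNP0143773.1), via silyl ether polyphenol 17 (not isolated)
Conditions: H2 (1 atm), Pd(OH)2/C, THF/EtOAc, rt; then HF·pyridine, THF, 0 °C
Reagents that add atoms: none
Why: global deprotection in which hydrogenolysis removes the eight benzyl ethers while the benzylic C4–O bond of the lower unit is still protected as a silyl ether, and fluoride then cleaves both triethylsilyl ethers without touching any stereocentre.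

## Compound list

1 | 2',3',4'-trihydroxyacetophenone (gallacetophenone) | CC(=O)c1ccc(O)c(O)c1O | starting material
2 | 1-[3,4-bis(benzyloxy)-2-hydroxyphenyl]ethan-1-one | CC(=O)c1ccc(OCc2ccccc2)c(OCc2ccccc2)c1O | intermediate
3 | 3,4-bis(benzyloxy)benzaldehyde | O=Cc1ccc(OCc2ccccc2)c(OCc2ccccc2)c1 | starting material
4 | (E)-1-[3,4-bis(benzyloxy)-2-hydroxyphenyl]-3-[3,4-bis(benzyloxy)phenyl]prop-2-en-1-one | O=C(/C=C/c1ccc(OCc2ccccc2)c(OCc2ccccc2)c1)c1ccc(OCc2ccccc2)c(OCc2ccccc2)c1O | intermediate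
5 | (E)-1-[3,4-bis(benzyloxy)-2-hydroxyphenyl]-3-[3,4-bis(benzyloxy)phenyl]prop-2-en-1-ol (racemic) | OC(/C=C/c1ccc(OCc2ccccc2)c(OCc2ccccc2)c1)c1ccc(OCc2ccccc2)c(OCc2ccccc2)c1O | intermediate (not isolated)
6 | rac-7,8-bis(benzyloxy)-2-[3,4-bis(benzyloxy)phenyl]-2H-chromene | C1(c2ccc(OCc3ccccc3)c(OCc3ccccc3)c2)Oc2c(ccc(OCc3ccccc3)c2OCc2ccccc2)C=C1 | intermediate
7 | rac-2,3-trans-{7,8-bis(benzyloxy)-2-[3,4-bis(benzyloxy)phenyl]chroman-3-yl}borane (one enantiomer drawn) | c1ccccc1COc1ccc([C@H]2Oc3c(ccc(OCc4ccccc4)c3OCc3ccccc3)C[C@@H]2B)cc1OCc1ccccc1 | intermediate (not isolated)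
8 | rac-(2R*,3S*)-7,8-bis(benzyloxy)-2-[3,4-bis(benzyloxy)phenyl]chroman-3-ol (one enantiomer drawn) | c1ccccc1COc1ccc([C@H]2Oc3c(ccc(OCc4ccccc4)c3OCc3ccccc3)C[C@@H]2O)cc1OCc1ccccc1 | intermediate
9 | rac-7,8-bis(benzyloxy)-2-[3,4-bis(benzyloxy)phenyl]chroman-3-one | O=C1Cc2ccc(OCc3ccccc3)c(OCc3ccccc3)c2OC1c1ccc(OCc2ccccc2)c(OCc2ccccc2)c1 | intermediate
10 | (2R,3R)-7,8-bis(benzyloxy)-2-[3,4-bis(benzyloxy)phenyl]chroman-3-ol | c1ccccc1COc1ccc([C@H]2Oc3c(ccc(OCc4ccccc4)c3OCc3ccccc3)C[C@H]2O)cc1OCc1ccccc1 | intermediate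
11 | (2R,3R,4S)-7,8-bis(benzyloxy)-2-[3,4-bis(benzyloxy)phenyl]chromane-3,4-diol | c1cc2c(c(OCc3ccccc3)c1OCc1ccccc1)O[C@H](c1ccc(OCc3ccccc3)c(OCc3ccccc3)c1)[C@H](O)[C@H]2O | intermediate
12 | (2R,3S,4S)-7,8-bis(benzyloxy)-2-[3,4-bis(benzyloxy)phenyl]-3,4-bis(triethylsilyloxy)chromane | c1cc2c(c(OCc3ccccc3)c1OCc1ccccc1)O[C@H](c1ccc(OCc3ccccc3)c(OCc3ccccc3)c1)[C@H](O[Si](CC)(CC)CC)[C@H]2O[Si](CC)(CC)CC | intermediate
13 | rac-{[7,8-bis(benzyloxy)-2-[3,4-bis(benzyloxy)phenyl]-2H-chromen-3-yl]oxy}trimethylsilane | C[Si](C)(C)OC1=Cc2ccc(OCc3ccccc3)c(OCc3ccccc3)c2OC1c1ccc(OCc2ccccc2)c(OCc2ccccc2)c1 | intermediate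
14 | rac-7,8-bis(benzyloxy)-2-[3,4-bis(benzyloxy)phenyl]-2H-chromen-3-yl phenyl(tosyloxy)iodanyl ether (O-bound trivalent-iodine enolate, the enolonium) | Cc1ccc(cc1)S(=O)(=O)OI(c1ccccc1)OC1=Cc2ccc(OCc3ccccc3)c(OCc3ccccc3)c2OC1c1ccc(OCc2ccccc2)c(OCc2ccccc2)c1 | intermediate (not isolated)
15 | 7,8-bis(benzyloxy)-2-[3,4-bis(benzyloxy)phenyl]-4-{(2R,3S,4S)-7,8-bis(benzyloxy)-2-[3,4-bis(benzyloxy)phenyl]-3,4-bis(triethylsilyloxy)chroman-6-yl}chroman-3-one (upper C2/C4 unassigned) | c1ccccc1COc1ccc(C2Oc3c(ccc(OCc4ccccc4)c3OCc3ccccc3)C(c3cc4c(c(OCc5ccccc5)c3OCc3ccccc3)O[C@H](c3ccc(OCc5ccccc5)c(OCc5ccccc5)c3)[C@H](O[Si](CC)(CC)CC)[C@H]4O[Si](CC)(CC)CC)C2=O)cc1OCc1ccccc1 | intermediate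
16 | (2R,3R,4S)-7,8-bis(benzyloxy)-2-[3,4-bis(benzyloxy)phenyl]-4-{(2R,3S,4S)-7,8-bis(benzyloxy)-2-[3,4-bis(benzyloxy)phenyl]-3,4-bis(triethylsilyloxy)chroman-6-yl}chroman-3-ol | c1ccccc1COc1ccc([C@H]2Oc3c(ccc(OCc4ccccc4)c3OCc3ccccc3)[C@@H](c3cc4c(c(OCc5ccccc5)c3OCc3ccccc3)O[C@H](c3ccc(OCc5ccccc5)c(OCc5ccccc5)c3)[C@H](O[Si](CC)(CC)CC)[C@H]4O[Si](CC)(CC)CC)[C@H]2O)cc1OCc1ccccc1 | intermediate
17 | (2R,3R,4R)-2-(3,4-dihydroxyphenyl)-4-[(2R,3S,4S)-2-(3,4-dihydroxyphenyl)-7,8-dihydroxy-3,4-bis(triethylsilyloxy)chroman-6-yl]chromane-3,7,8-triol | Oc1ccc([C@H]2Oc3c(ccc(O)c3O)[C@@H](c3cc4c(c(O)c3O)O[C@H](c3ccc(O)c(O)c3)[C@H](O[Si](CC)(CC)CC)[C@H]4O[Si](CC)(CC)CC)[C@H]2O)cc1O | intermediate (not isolated)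
18 | (2R,3R,4R)-2-(3,4-dihydroxyphenyl)-4-[(2R,3R,4S)-2-(3,4-dihydroxyphenyl)-3,4,7,8-tetrahydroxychroman-6-yl]chromane-3,7,8-triol (CNP0143773.1) | Oc1ccc([C@H]2Oc3c(ccc(O)c3O)[C@@H](c3cc4c(c(O)c3O)O[C@H](c3ccc(O)c(O)c3)[C@H](O)[C@H]4O)[C@H]2O)cc1O | target

## Step count and risks

Total step count: 12. Longest linear sequence: 11 steps (steps 1–8, then 10, 11 and 12).

The three steps most likely to fail:

Step 10 (enolonium coupling). The trivalent-iodine reagent may oxidise the benzyloxy-arenes, the product ketone can be arylated a second time on its own ring A, and the benzylic silyl ether of 12 may ionise under the Lewis acid. Fallback: setting out from 13, NBS (THF, −78 °C) gives the racemic 4-bromo-flavan-3-one F1. Halide abstraction with AgOTf in the presence of 2,6-di-tert-butyl-4-methylpyridine and 12 (CH2Cl2, −78 °C) then generates the same α-keto benzylic cation without any iodine oxidant or BF3, and arylation by 12 comes back to the route at 15.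

Step 11 (double dynamic kinetic resolution on a hindered dimer ketone). The catalyst may reduce the crowded ketone slowly, or may not discriminate the two 2,4-cis series. Fallback: substrate control instead of catalyst control, setting out from 10. Dess–Martin oxidation gives the (2R)-flavan-3-one F2, and LiN(SiMe3)2/Me3SiCl (THF, −78 °C) gives the (2R)-trimethylsilyl enol ether F3. The step 10 conditions with 12, followed by deprotonation at C4 with KN(SiMe3)2 and kinetic protonation from the face opposite the 2-aryl group, give the 2,4-cis dimer ketone F4. LiBH(s-Bu)3 (THF, −78 °C) then delivers hydride anti to both aryl groups and comes back to the route at 16.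

Step 6 (dynamic kinetic resolution of the flavan-3-one). Racemisation at C2 may be too slow, or the enantioselectivity on this ketone class too low. Fallback: classical resolution, setting out from 9. LiBH(s-Bu)3 (THF, −78 °C) gives the racemic 2,3-cis flavan-3-ol F5. Esterification with (S)-2-methoxy-2-phenylacetic acid (DCC, DMAP, CH2Cl2) and separation of the two diastereomers gives the (2R,3R)-flavan-3-yl (S)-2-methoxy-2-phenylacetate F6. LiOH (THF/H2O) then comes back to the route at 10.

## Further compounds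

F1 | step 10 | rac-4-bromo-7,8-bis(benzyloxy)-2-[3,4-bis(benzyloxy)phenyl]chroman-3-one | O=C1C(Br)c2ccc(OCc3ccccc3)c(OCc3ccccc3)c2OC1c1ccc(OCc2ccccc2)c(OCc2ccccc2)c1
F2 | step 11 | (2R)-7,8-bis(benzyloxy)-2-[3,4-bis(benzyloxy)phenyl]chroman-3-one | c1ccccc1COc1ccc([C@H]2Oc3c(ccc(OCc4ccccc4)c3OCc3ccccc3)CC2=O)cc1OCc1ccccc1
F3 | step 11 | (2R)-{[7,8-bis(benzyloxy)-2-[3,4-bis(benzyloxy)phenyl]-2H-chromen-3-yl]oxy}trimethylsilane | c1ccccc1COc1ccc([C@H]2Oc3c(ccc(OCc4ccccc4)c3OCc3ccccc3)C=C2O[Si](C)(C)C)cc1OCc1ccccc1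
F4 | step 11 | (2R,4S)-7,8-bis(benzyloxy)-2-[3,4-bis(benzyloxy)phenyl]-4-{(2R,3S,4S)-7,8-bis(benzyloxy)-2-[3,4-bis(benzyloxy)phenyl]-3,4-bis(triethylsilyloxy)chroman-6-yl}chroman-3-one (2,4-cis) | c1ccccc1COc1ccc([C@H]2Oc3c(ccc(OCc4ccccc4)c3OCc3ccccc3)[C@@H](c3cc4c(c(OCc5ccccc5)c3OCc3ccccc3)O[C@H](c3ccc(OCc5ccccc5)c(OCc5ccccc5)c3)[C@H](O[Si](CC)(CC)CC)[C@H]4O[Si](CC)(CC)CC)C2=O)cc1OCc1ccccc1
F5 | step 6 | rac-(2R*,3R*)-7,8-bis(benzyloxy)-2-[3,4-bis(benzyloxy)phenyl]chroman-3-ol (racemate, one enantiomer drawn) | c1ccccc1COc1ccc([C@H]2Oc3c(ccc(OCc4ccccc4)c3OCc3ccccc3)C[C@H]2O)cc1OCc1ccccc1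
F6 | step 6 | (2R,3R)-7,8-bis(benzyloxy)-2-[3,4-bis(benzyloxy)phenyl]chroman-3-yl (2S)-2-methoxy-2-phenylacetate | c1ccccc1COc1ccc([C@H]2Oc3c(ccc(OCc4ccccc4)c3OCc3ccccc3)C[C@H]2OC(=O)[C@@H](OC)c2ccccc2)cc1OCc1ccccc1
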